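**Plan**

- Retrosynthesis: the C8–OMe bond is cut first (back to C8–Br, then C8–H). Ring C is then cut in one stroke at O1–C8a, C4a–C4 and O1–C2, giving a ring-A aryne (stored as its ortho-silylaryl triflate) and 3-(3,4,5-trimethoxyphenyl)propiolic acid.
- Enabling feature: the adjacent ring-A carbons C8a and C4a bear O1 and the carbonyl carbon C4, the ortho-hydroxyaryl ketone pattern left when an aryne inserts into a carboxylic acid C–O bond. The C5 oxygen next to C4a polarises that aryne.
- Forward, ring A: 4-O-methylgallic acid is benzylated, degraded to the phenol, ortho-brominated and converted into the silyl triflate.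
- Forward, ring B with C2–C3–C4: 5-ethynyl-1,2,3-trimethoxybenzene is carboxylated with CO2.
- Ring C is the only ring made and closes in the aryne step. Debenzylation, bromination at C8 and Cu-mediated methoxylation then complete ring A.
- Stereochemistry: the target has no stereocentre and no stereogenic double bond, so nothing has to be set or preserved.

Key step: step 8

Assumption: compounds 1 and 11 are taken as purchasable, and flavone numbering (O1, C2–C4, C4a, C5–C8, C8a, ring B primed) is used for all chromenones.

**Route**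

Step 1
Reactants: 1 3,5-dihydroxy-4-methoxybenzoic acid (4-O-methylgallic acid)
Product: 2 benzyl 3,5-bis(benzyloxy)-4-methoxybenzoate
Conditions: BnBr (3.5 equiv), K2CO3, DMF, 60 °C
Reagents that add atoms: benzyl bromide, BrCc1ccccc1
Why: Williamson O-alkylation of both phenols together with carboxylate alkylation masks all acidic sites in one operation, and benzyl is chosen because it can later be removed without touching the methyl ethers.

Step 2
Reactants: 2 benzyl 3,5-bis(benzyloxy)-4-methoxybenzoate
Product: 3 [3,5-bis(benzyloxy)-4-methoxyphenyl]methanol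
Conditions: LiAlH4, THF, 0 °C to rt
Reagents that add atoms: none
Why: Hydride reduction of the ester gives the primary benzylic alcohol, while aryl benzyl and methyl ethers are inert to LiAlH4.

Step 3
Reactants: 3 [3,5-bis(benzyloxy)-4-methoxyphenyl]methanol
Product: 4 3,5-bis(benzyloxy)-4-methoxybenzaldehyde
Conditions: activated MnO2 (excess), CH2Cl2, rt
Reagents that add atoms: none
Why: Benzylic alcohol oxidation with MnO2 stops cleanly at the aldehyde and leaves the ethers untouched.

Step 4
Reactants: 4 3,5-bis(benzyloxy)-4-methoxybenzaldehyde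
Product: 6 3,5-bis(benzyloxy)-4-methoxyphenol, via aryl formate 5 (not isolated)
Conditions: mCPBA, CH2Cl2, 0 °C to rt; then K2CO3, MeOH, rt
Reagents that add atoms: 3-chloroperoxybenzoic acid (mCPBA), O=C(OO)c1cccc(Cl)c1
Why: In this Baeyer–Villiger (Dakin-type) oxidation the electron-rich trialkoxyphenyl group migrates in preference to hydride, and mild methanolysis of the resulting formate frees the phenol without affecting the benzyl ethers.

Step 5
Reactants: 6 3,5-bis(benzyloxy)-4-methoxyphenol
Product: 7 3,5-bis(benzyloxy)-2-bromo-4-methoxyphenol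
Conditions: NBS (1.0 equiv), CH2Cl2, −78 to 0 °C
Reagents that add atoms: N-bromosuccinimide, O=C1CCC(=O)N1Br
Why: Electrophilic aromatic bromination can only give one monobromide, because the two free positions of the symmetric phenol are equivalent and each is ortho to the hydroxyl, and one equivalent of NBS in the cold should hold the reaction at that stage.

Step 6
Reactants: 7 3,5-bis(benzyloxy)-2-bromo-4-methoxyphenol
Product: 10 3,5-bis(benzyloxy)-4-methoxy-2-(trimethylsilyl)phenyl trifluoromethanesulfonate, via aryl trimethylsilyl ether 8 (not isolated), via lithium 2-silylphenoxide 9 (not isolated)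
Conditions: HMDS, THF, reflux; evaporate; n-BuLi, THF, −100 °C; Tf2O, −100 to −78 °C
Reagents that add atoms: hexamethyldisilazane, C[Si](C)(C)N[Si](C)(C)C; trifluoromethanesulfonic anhydride, O=S(=O)(OS(=O)(=O)C(F)(F)F)C(F)(F)F
Why: O-silylation, bromine–lithium exchange (faster at −100 °C than benzylic deprotonation) and 1,3 O-to-C silyl migration (retro-Brook rearrangement) put silicon on carbon, and the released phenoxide is trapped by Tf2O, which is the standard passage from ortho-bromophenols to ortho-silylaryl triflates.

Step 7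
Reactants: 11 5-ethynyl-1,2,3-trimethoxybenzene
Product: 13 3-(3,4,5-trimethoxyphenyl)propiolic acid, via lithium acetylide 12 (not isolated)
Conditions: n-BuLi, THF, −78 °C; CO2; aq. HCl, 0 °C
Reagents that add atoms: carbon dioxide, O=C=O
Why: Deprotonation of the terminal alkyne and carboxylation of the lithium acetylide is the standard route to arylpropiolic acids, and cold acidification avoids decarboxylation.

Step 8
Reactants: 10 3,5-bis(benzyloxy)-4-methoxy-2-(trimethylsilyl)phenyl trifluoromethanesulfonate; 13 3-(3,4,5-trimethoxyphenyl)propiolic acid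
Product: 16 5,7-bis(benzyloxy)-6-methoxy-2-(3,4,5-trimethoxyphenyl)-4H-chromen-4-one, via aryne 14 (not isolated), via cesium ynone phenoxide 15 (not isolated)
Conditions: CsF (4 equiv), THF, 125 °C, sealed tube
Reagents that add atoms: none
Why: Fluoride removes the trimethylsilyl group and triflate departs to give aryne 14, to which the cesium carboxylate of 13 adds through oxygen at the aryne carbon remote from the flanking benzyloxy group; the aryl anion left beside that oxygen attacks the ester carbonyl, and the strained four-membered alkoxide opens to the ortho-acylphenoxide 15, so that the aryne has inserted into the acid C–O bond (O1–C8a and C4–C4a formed). The closest known reaction type is this very insertion of arynes into carboxylic acids, which gives ortho-hydroxyaryl ketones and, from arylpropiolic acids under CsF in hot THF, flavones. Ring C then closes by 6-endo-dig oxa-Michael addition of the phenoxide to the β-carbon of the ynone (O1–C2), the resulting vinyl anion taking up the proton that the acid supplied, whereas the 5-exo-dig mode leading to an aurone would need anti-Michael attack. No stereocentre is created. The selectivity required is regiochemical, oxygen having to bond to the carbon that becomes C8a and not C4a, and it is secured by the σ-withdrawing C5 benzyloxy group adjacent to the triple bond, which distorts the aryne so that the distal carbon is the electrophilic one and the negative charge develops next to oxygen, while C8 carries only hydrogen and exerts no opposing bias. Premature protonation of the aryl anion, which would stop at the aryl ester, is countered by the high temperature and by having the acid as the only proton source.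

Step 9
Reactants: 16 5,7-bis(benzyloxy)-6-methoxy-2-(3,4,5-trimethoxyphenyl)-4H-chromen-4-one
Product: 17 5,7-dihydroxy-6-methoxy-2-(3,4,5-trimethoxyphenyl)-4H-chromen-4-one
Conditions: H2 (1 atm), 10% Pd/C, THF/MeOH, rt
Reagents that add atoms: none
Why: Hydrogenolysis of aryl benzyl ethers over Pd/C at ambient pressure should leave the C2–C3 double bond, the carbonyl and the methyl ethers of the flavone intact.

Step 10
Reactants: 17 5,7-dihydroxy-6-methoxy-2-(3,4,5-trimethoxyphenyl)-4H-chromen-4-one
Product: 18 8-bromo-5,7-dihydroxy-6-methoxy-2-(3,4,5-trimethoxyphenyl)-4H-chromen-4-one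
Conditions: NBS (1.0 equiv), DMF, 0 °C
Reagents that add atoms: N-bromosuccinimide, O=C1CCC(=O)N1Br
Why: In this electrophilic aromatic bromination C8 is the only free carbon of ring A, ortho to the free C7 hydroxyl and para to the C5 hydroxyl, and should therefore react well ahead of C3 and of the ring-B positions, which have no free phenol to activate them.

Step 11
Reactants: 18 8-bromo-5,7-dihydroxy-6-methoxy-2-(3,4,5-trimethoxyphenyl)-4H-chromen-4-one
Product: 19 5,7-dihydroxy-6,8-dimethoxy-2-(3,4,5-trimethoxyphenyl)-4H-chromen-4-one (5,7-dihydroxy-6,8,3',4',5'-pentamethoxyflavone)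
Conditions: NaOMe (excess), CuBr, DMF/MeOH, 110 °C; then aq. HCl
Reagents that add atoms: sodium methoxide, [Na+].[O-]C
Why: Cu-mediated substitution of an aryl bromide by methoxide (Ullmann-type ether synthesis) is an established reaction type for 6- and 8-bromo-5,7-dihydroxyflavones, the phenoxides shield the pyranone from ring opening, and any ring-opening and reclosure through the other phenol oxygen would lead to the same product because C6 and C8 end up alike.

**Compound list**

1 | 3,5-dihydroxy-4-methoxybenzoic acid (4-O-methylgallic acid) | COc1c(O)cc(C(=O)O)cc1O | starting material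
2 | benzyl 3,5-bis(benzyloxy)-4-methoxybenzoate | COc1c(OCc2ccccc2)cc(C(=O)OCc2ccccc2)cc1OCc1ccccc1 | intermediate
3 | [3,5-bis(benzyloxy)-4-methoxyphenyl]methanol | COc1c(OCc2ccccc2)cc(CO)cc1OCc1ccccc1 | intermediate
4 | 3,5-bis(benzyloxy)-4-methoxybenzaldehyde | COc1c(OCc2ccccc2)cc(C=O)cc1OCc1ccccc1 | intermediate
5 | 3,5-bis(benzyloxy)-4-methoxyphenyl formate | COc1c(OCc2ccccc2)cc(OC=O)cc1OCc1ccccc1 | intermediate
6 | 3,5-bis(benzyloxy)-4-methoxyphenol | COc1c(OCc2ccccc2)cc(O)cc1OCc1ccccc1 | intermediate
7 | 3,5-bis(benzyloxy)-2-bromo-4-methoxyphenol | COc1c(OCc2ccccc2)cc(O)c(Br)c1OCc1ccccc1 | intermediate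
8 | [3,5-bis(benzyloxy)-2-bromo-4-methoxyphenoxy]trimethylsilane | COc1c(OCc2ccccc2)cc(O[Si](C)(C)C)c(Br)c1OCc1ccccc1 | intermediate
9 | lithium 3,5-bis(benzyloxy)-4-methoxy-2-(trimethylsilyl)phenoxide | COc1c(OCc2ccccc2)cc([O-])c([Si](C)(C)C)c1OCc1ccccc1.[Li+] | intermediate
10 | 3,5-bis(benzyloxy)-4-methoxy-2-(trimethylsilyl)phenyl trifluoromethanesulfonate | COc1c(OCc2ccccc2)cc(OS(=O)(=O)C(F)(F)F)c([Si](C)(C)C)c1OCc1ccccc1 | intermediate
11 | 5-ethynyl-1,2,3-trimethoxybenzene | COc1cc(C#C)cc(OC)c1OC | starting material
12 | lithium (3,4,5-trimethoxyphenyl)acetylide | COc1cc(C#[C-])cc(OC)c1OC.[Li+] | intermediate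
13 | 3-(3,4,5-trimethoxyphenyl)propiolic acid | COc1cc(C#CC(=O)O)cc(OC)c1OC | intermediate
14 | 3,5-bis(benzyloxy)-4-methoxybenzyne (1,2-didehydro-3,5-bis(benzyloxy)-4-methoxybenzene) | COC1=C(OCc2ccccc2)C#CC=C1OCc1ccccc1 | intermediate
15 | cesium 3,5-bis(benzyloxy)-4-methoxy-2-[3-(3,4,5-trimethoxyphenyl)propioloyl]phenoxide | COc1cc(C#CC(=O)c2c([O-])cc(OCc3ccccc3)c(OC)c2OCc2ccccc2)cc(OC)c1OC.[Cs+] | intermediate
16 | 5,7-bis(benzyloxy)-6-methoxy-2-(3,4,5-trimethoxyphenyl)-4H-chromen-4-one | COc1cc(-c2cc(=O)c3c(OCc4ccccc4)c(OC)c(OCc4ccccc4)cc3o2)cc(OC)c1OC | intermediate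
17 | 5,7-dihydroxy-6-methoxy-2-(3,4,5-trimethoxyphenyl)-4H-chromen-4-one | COc1cc(-c2cc(=O)c3c(O)c(OC)c(O)cc3o2)cc(OC)c1OC | intermediate
18 | 8-bromo-5,7-dihydroxy-6-methoxy-2-(3,4,5-trimethoxyphenyl)-4H-chromen-4-one | COc1cc(-c2cc(=O)c3c(O)c(OC)c(O)c(Br)c3o2)cc(OC)c1OC | intermediate
19 | 5,7-dihydroxy-6,8-dimethoxy-2-(3,4,5-trimethoxyphenyl)-4H-chromen-4-one | COc1cc(-c2cc(=O)c3c(O)c(OC)c(O)c(OC)c3o2)cc(OC)c1OC | target

**Step count**

Total steps: 11. Longest linear sequence: 10 (steps 1–6, then 8–11); step 7 is the one-step side branch.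

**Steps most likely to fail**

Step 8. The aryl anion may be protonated before it migrates onto the carboxyl carbon, so that plain O-arylation replaces insertion, and the propiolate may lose CO2 at 125 °C before it is consumed. The fallback sets out from phenol 6 and alkyne 11 and returns to the route at 16. Iodination of 6 with NIS (CH2Cl2, −78 to 0 °C) should give 3,5-bis(benzyloxy)-2-iodo-4-methoxyphenol F1. Carbonylative Sonogashira coupling of this iodophenol with 11 under CO (PdCl2(dppf), Et2NH, 120 °C), with amine-mediated 6-endo ring closure in the same flask, is a known flavone synthesis and would deliver 16. In this variant C4 comes from CO and the C4–C4a bond is made by acylpalladium chemistry instead of by the aryne.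

Step 11. Substitution may be slow on the electron-rich bis-phenoxide, and reductive loss of bromine may then outrun C–O bond formation. The fallback sets out from 18 and returns at 19. Benzylation of both phenols (BnBr, K2CO3, DMF, 60 °C) would give 5,7-bis(benzyloxy)-8-bromo-6-methoxy-2-(3,4,5-trimethoxyphenyl)-4H-chromen-4-one F2, a neutral aryl bromide. Pd-catalysed C–O cross-coupling with methanol (Pd2(dba)3, tBuBrettPhos, Cs2CO3, toluene/MeOH, 80 °C) would then give 5,7-bis(benzyloxy)-6,8-dimethoxy-2-(3,4,5-trimethoxyphenyl)-4H-chromen-4-one F3. Hydrogenolysis (H2, Pd/C, THF/MeOH) would release 19.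

Step 6. Migration of silicon from oxygen to the crowded carbon between two oxygen substituents may be incomplete, the aryllithium being protonated instead, and triflation of the hindered phenoxide may lag. The fallback sets out from phenol 6, bypasses 7, and returns at 10; silicon is brought in by an external electrophile after directed ortho-metalation.
- Isopropyl isocyanate with catalytic Et3N would give 3,5-bis(benzyloxy)-4-methoxyphenyl N-isopropylcarbamate F4.
- TBSOTf/TMEDA would mask the N–H in the flask as 3,5-bis(benzyloxy)-4-methoxyphenyl N-(tert-butyldimethylsilyl)-N-isopropylcarbamate F5.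
- Carbamate-directed ortho-lithiation (n-BuLi, TMEDA, Et2O, −78 °C) and TMSCl quench would give 3,5-bis(benzyloxy)-4-methoxy-2-(trimethylsilyl)phenyl N-(tert-butyldimethylsilyl)-N-isopropylcarbamate F6.
- Acidic work-up would remove the N-silyl group to leave 3,5-bis(benzyloxy)-4-methoxy-2-(trimethylsilyl)phenyl N-isopropylcarbamate F7.
- DBU/Et2NH in MeCN at 40 °C would cleave the carbamate to 3,5-bis(benzyloxy)-4-methoxy-2-(trimethylsilyl)phenol F8, which PhNTf2 would triflate in the same flask to give 10.

Further compounds

F1 | step 8 | 3,5-bis(benzyloxy)-2-iodo-4-methoxyphenol | COc1c(OCc2ccccc2)cc(O)c(I)c1OCc1ccccc1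
F2 | step 11 | 5,7-bis(benzyloxy)-8-bromo-6-methoxy-2-(3,4,5-trimethoxyphenyl)-4H-chromen-4-one | COc1cc(-c2cc(=O)c3c(OCc4ccccc4)c(OC)c(OCc4ccccc4)c(Br)c3o2)cc(OC)c1OC
F3 | step 11 | 5,7-bis(benzyloxy)-6,8-dimethoxy-2-(3,4,5-trimethoxyphenyl)-4H-chromen-4-one | COc1cc(-c2cc(=O)c3c(OCc4ccccc4)c(OC)c(OCc4ccccc4)c(OC)c3o2)cc(OC)c1OC
F4 | step 6 | 3,5-bis(benzyloxy)-4-methoxyphenyl N-isopropylcarbamate | COc1c(OCc2ccccc2)cc(OC(=O)NC(C)C)cc1OCc1ccccc1
F5 | step 6 | 3,5-bis(benzyloxy)-4-methoxyphenyl N-(tert-butyldimethylsilyl)-N-isopropylcarbamate | COc1c(OCc2ccccc2)cc(OC(=O)N(C(C)C)[Si](C)(C)C(C)(C)C)cc1OCc1ccccc1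
F6 | step 6 | 3,5-bis(benzyloxy)-4-methoxy-2-(trimethylsilyl)phenyl N-(tert-butyldimethylsilyl)-N-isopropylcarbamate | COc1c(OCc2ccccc2)cc(OC(=O)N(C(C)C)[Si](C)(C)C(C)(C)C)c([Si](C)(C)C)c1OCc1ccccc1
F7 | step 6 | 3,5-bis(benzyloxy)-4-methoxy-2-(trimethylsilyl)phenyl N-isopropylcarbamate | COc1c(OCc2ccccc2)cc(OC(=O)NC(C)C)c([Si](C)(C)C)c1OCc1ccccc1
F8 | step 6 | 3,5-bis(benzyloxy)-4-methoxy-2-(trimethylsilyl)phenol | COc1c(OCc2ccccc2)cc(O)c([Si](C)(C)C)c1OCc1ccccc1
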